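A half-life of 6.88 s for the exchange of target and isomer of the product in grey, against a stop at 20 s, is the number on which the next run hangs.

    starting material ⇌ other conformer (K1 = 0.027, k1 = 0.17 s⁻¹, Ea1 = 73.0 kJ mol⁻¹, ΔH1 = −18.0 kJ mol⁻¹)
    starting material → target (k2 = 0.021 s⁻¹, Ea2 = 84.0 kJ mol⁻¹)
    other conformer → isomer of the product (k3 = 0.028 s⁻¹, Ea3 = 74.0 kJ mol⁻¹)
    target ⇌ isomer of the product (K4 = 0.84, k4 = 0.046 s⁻¹, Ea4 = 64.0 kJ mol⁻¹, ΔH4 = −38.0 kJ mol⁻¹)
    starting material + target → side product (k5 = 0.050 M⁻¹ s⁻¹, Ea5 = 56.0 kJ mol⁻¹)
    starting material ⇌ dormant form (K6 = 1.6, k6 = 0.066 s⁻¹, Ea6 = 83.0 kJ mol⁻¹, ΔH6 = −45.0 kJ mol⁻¹)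
    solid substrate ⇌ starting material, rate k7*(cs7 - [starting material]) while solid is left; crystals form when [starting material] > cs7 (cs7 = 0.059 M, k7 = 0.039 s⁻¹)
    (constants at 5 °C)

the same everywhere: solid substrate 0.20 M; time 20 s

| charge | temperature |
|---|---|
| red | 20 °C |
| teal | 35 °C |
| violet | −10 °C |
| grey | 5 °C |

- a species is counted by the solid substrate in it: one side product counts as two
- given per volume of solution although it is solid: solid substrate
- at 5 °C the constants are as listed, elsewhere as the activation energies and enthalpies make them
- at the start none of the solid substrate is in solution
- in a conversion other conformer counts as not yet reacted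
- what has only dissolved of solid substrate counts as not reacted

- the best flask by share of target in all that became target or isomer of the product or side product; "all alike" if 1.5 percentage points covers them all (red / teal / violet / grey / all alike)
- share of target in all that became target or isomer of the product or side product, red
- share of target in all that became target or isomer of the product or side product, teal
- share of target in all that became target or isomer of the product or side product, violet
- share of target in all that became target or isomer of the product or side product, grey

- The next run needs a temperature, a stop and a charge of solid substrate, so the reckoning asks how each moves the share of target. It uses grey, where the constants stand as listed: K = 0.84 is the equilibrium constant of isomer over target, and k = 0.046 s⁻¹ is the forward constant of that exchange.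
- The reckoning assumes that target arrives at a steady rate F from the start, and it sets aside the side product and the route through the other conformer.
- Target and isomer then total Ft, and the isomer Q obeys dQ/dt + λQ = kFt, with relaxation rate λ = k + k/K = 0.101 s⁻¹.
- Integration gives Q/(Ft) = qB, where q = K/(1 + K) and B = 1 − (1 − e^(−x))/x, with x = λt. F cancels, so the share depends on K and x, not on how fast the solid dissolves, and the charge can stay.
- In grey x = 2.02 and B = 0.570. The lagged share s = 1 − qB, the target share of a steadily fed pair at the stop, is therefore 74.0 %. That is higher than the equilibrium share of 54.3 %, because the half-life, though shorter than the stop, still leaves the newest target unexchanged.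
- B grows with x, so a later stop lowers s in grey, and the stop stays at 20 s.
- For large x, s tends to 1/(1 + K), which is thermodynamic control. For small x, qB tends to kt/2, free of K, which is kinetic control. With 64.0 kJ mol⁻¹ in the exchange, violet has the smaller k and is expected to hold the higher share. This reckoning gives no figure for violet, but it commits to violet for a run judged by share.
- The forecast named violet with 74.2 % for red, 83.5 % for teal, 87.7 % for violet and 75.5 % for grey; it called the violet figure kinetic and said of teal, with T for target, “warm equilibrium favours T”.
- The flasks give 74.3 % for red, 83.6 % for teal, 88.0 % for violet and 75.6 % for grey, so violet has the highest share. Grey holds 2.00 % target and 0.621 % isomer of the product at 20.0 s, which is 76.3 % target in that pair against the reckoned 74.0 %. Put to 200 s, the same formula lowers s to 56.6 %, and grey then holds 56.1 % in the pair.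
- The neighbour at 35 °C is red run at teal's temperature, so it has teal's constant 0.170. With B taken as close to one, s comes to 85.5 %. The computed flask gives 83.6 %, with 16.8 % target and 2.82 % isomer of the product.

Its constants are made up.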